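Numbering used throughout: C1=C2 is the ring alkene, with C1 bonded to C15 (CMe2). C3 = CHMe, C4 = ketone, C5 = pyran CH–O, C6 = CH2, C7 = CHMe, C8 = CH–O-acyl, C9 = hemiketal, C10 = CHOH, C11 = C(Me)–O, C12 and C13 = CH2, C14 = THF CH–O.

Assumption: compounds 1, 8 and 16 are purchased. Compound 1 is the silyl ether of (S)-glycidol, and 8 is the L-glutamic acid lactone ester.

## Retrosynthetic overview
1. The hemiketal/C10-OH pair is released last from a spiro-acetonide. C4=O comes from a carbinol, and the 15-membered ring is closed by E-selective RCM at C1=C2.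
2. The C15–C1 bond (quaternary carbon) comes from the C15 tertiary carbinol by photochemical Ir/Ni deoxygenative vinylation. C2/C3 come from chelation-controlled crotylation of the C4 aldehyde.
3. The cis-THF, with C11 and C10 set from C14, comes from a diol-templated osmium oxidative cyclisation of an E-trisubstituted alkene.
4. The C9–C10 union joins an alkenyllithium (C10–C15, C14 bought) to an all-cis δ-lactone (C4–C9, C5 bought). C7 and C8 are relayed from C5.
5. Ring order: pyran (δ-lactone, then hemiketal), then THF, then the macrocycle.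

## Route

**Step 1**
Reactants: 1, (R)-tert-butyl(oxiran-2-ylmethoxy)diphenylsilane; 2, ethyl propiolate
Product: 3, ethyl (R)-6-(TBDPS-oxy)-5-hydroxyhex-2-ynoate
Conditions: 2, n-BuLi, THF, −78 °C; BF3·OEt2; then 1, −78 °C
Reagents that add atoms: ethyl propiolate (2), C#CC(=O)OCC
Why: BF3-promoted (Yamaguchi–Hirao) alkynylation opens the epoxide at the terminal CH2 (C6), so the purchased C5 stereocentre is not touched.

**Step 2**
Reactants: 3
Product: 4, (R)-6-(TBDPS-oxymethyl)-4-methyl-5,6-dihydro-2H-pyran-2-one
Conditions: Me2CuLi (3 equiv), Et2O, −78 to −20 °C; then cat. p-TsOH, CH2Cl2, rt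
Reagents that add atoms: lithium dimethylcuprate, C[Cu-]C.[Li+]
Why: Syn-carbocupration of the ynoate places the chain cis to the ester, so the (Z)-enoate lactonises on the C5 hydroxyl.

**Step 3**
Reactants: 4
Product: 5, (4R,6R)-6-(TBDPS-oxymethyl)-4-methyltetrahydropyran-2-one (4,6-cis)
Conditions: H2 (1 atm), 10% Pd/C, EtOAc, rt
Reagents that add atoms: none
Why: Heterogeneous hydrogenation delivers H2 to the ring face opposite the C5 side chain, which sets C7 (R) cis to it.

**Step 4**
Reactants: 5
Product: 6, (3S,4R,6R)-3-hydroxy lactone (OH trans to the 4-methyl)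
Conditions: KHMDS, THF, −78 °C; (±)-2-(phenylsulfonyl)-3-phenyloxaziridine; CSA quench
Reagents that add atoms: racemic 2-(phenylsulfonyl)-3-phenyloxaziridine, O=S(=O)(c1ccccc1)N1OC1c1ccccc1
Why: In this enolate hydroxylation the oxidant attacks the lactone enolate anti to the adjacent C7 methyl, giving the 3,4-trans carbinol (C8 epimeric to the target).

**Step 5**
Reactants: 6
Product: 7, (3R,4R,6R)-3-hydroxy-4-methyl-6-(TBDPS-oxymethyl)tetrahydropyran-2-one (all-cis)
Conditions: HCO2H, PPh3, DIAD, toluene, 0 °C to rt; then NaHCO3, MeOH, 0 °C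
Reagents that add atoms: formic acid (supplies the inverted oxygen), O=CO
Why: Mitsunobu SN2 inversion at the carbonyl-activated α-carbon sets C8 (R, axial O), and the formate is cleaved in the work-up.

**Step 6**
Reactants: 8, ethyl (S)-5-oxotetrahydrofuran-2-carboxylate
Product: 9, (S)-5-(2-hydroxypropan-2-yl)dihydrofuran-2(3H)-one
Conditions: MeMgBr (2.2 equiv), THF, −78 °C
Reagents that add atoms: methylmagnesium bromide, C[Mg]Br
Why: Double Grignard addition takes place at the chelation-activated α-alkoxy ester faster than at the lactone, building C15(Me)2OH next to the purchased C14 (S).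

**Step 7**
Reactants: 9
Product: 10, (5S)-5-(2-hydroxypropan-2-yl)tetrahydrofuran-2-ol (anomer mixture)
Conditions: DIBAL-H (2.2 equiv), CH2Cl2, −78 °C
Reagents that add atoms: none
Why: Partial reduction of the lactone stops at the stable aluminium lactolate.

**Step 8**
Reactants: 10
Product: 11, (S)-2-methylhept-6-yne-2,3-diol
Conditions: dimethyl (1-diazo-2-oxopropyl)phosphonate, K2CO3, MeOH, rt
Reagents that add atoms: Ohira–Bestmann reagent (adds C10), COP(=O)(OC)C(=[N+]=[N-])C(C)=O
Why: Seyferth–Gilbert/Ohira–Bestmann homologation acts on the open hydroxy-aldehyde form of the lactol to give the terminal alkyne.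

**Step 9**
Reactants: 11
Product: 12, (S,E)-7-iodo-2,6-dimethylhept-6-ene-2,3-diol
Conditions: Me3Al (5 equiv), Cp2ZrCl2 (0.5 equiv), CH2Cl2, 0 °C to rt; then I2, THF, −30 °C
Reagents that add atoms: trimethylaluminium, C[Al](C)C; iodine, II
Why: Negishi carboalumination is a strict syn Me–Al addition, and iodinolysis proceeds with retention, giving >98% E alkene with the OH groups masked as aluminium alkoxides.

**Step 10**
Reactants: 12; 7
Product: 13, the C9 hemiketal (in equilibrium with the open δ-hydroxy E-enone). It is a 2-[(1E,5S)-5,6-dihydroxy-2,6-dimethylhept-1-enyl]-tetrahydropyran-2,3-diol that keeps the C5, C7 and C8 substituents of 7.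
Conditions: 12: MeLi (2.0 equiv), then t-BuLi (2.1 equiv), Et2O, −78 °C. 7: LiHMDS (1.0 equiv), THF, −78 °C. Combine at −78 °C and quench with AcOH.
Reagents that add atoms: none
Why: Stereoretentive I/Li exchange is followed by a single 1,2-addition to the lactone, whose tetrahedral adduct persists at −78 °C; this forms C9–C10, and the anomeric effect places the C9 OH axial.

**Step 11**
Reactants: 13
Product: 14, the cis-2,5-THF with 10S-OH, 11R, 14S and a free C15 tertiary OH (pyran hemiketal unchanged)
Conditions: K2OsO2(OH)4 (5 mol %), pyridine N-oxide (2 equiv), citric acid, Cu(OTf)2, MeCN/aq. buffer pH 6.5, 60 °C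
Reagents that add atoms: pyridine N-oxide (terminal oxidant and source of the C10 oxygen via Os=O), [O-][n+]1ccccc1
Why: In this osmium(VI) oxidative cyclisation the 14,15-diol chelates Os and adds O14 and Os=O syn across the E C10=C11 bond, so only the 2,5-cis THF forms; C14 fixes C11 and the alkene geometry fixes C10.

**Step 12**
Reactants: 14
Product: 15, the O9,O10-isopropylidene spiroketal (C8-OH and C15-OH free)
Conditions: 2,2-dimethoxypropane, PPTS, acetone, rt
Reagents that add atoms: 2,2-dimethoxypropane, COC(C)(C)OC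
Why: Thermodynamic acetonide formation takes the anomeric OH and the exocyclic C10 OH, as in 1,2-O-isopropylidene ketopyranoses, because O8 and O9 are trans-diaxial and cannot bridge.

**Step 13**
Reactants: 15; 16, (E)-3-methylpent-2-enoic acid
Product: 17, the C8 (E)-3-methylpent-2-enoate
Conditions: 16, 2,4,6-trichlorobenzoyl chloride, Et3N, toluene; then 15, DMAP, rt
Reagents that add atoms: (E)-3-methylpent-2-enoic acid (16), CC/C(C)=C/C(=O)O
Why: Yamaguchi esterification acylates the only secondary OH present, and the tertiary C15 OH is inert.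

**Step 14** (key step)
Reactants: 17; 18, vinyl bromide
Product: 19, C15(Me)2–CH=CH2 (new C15–C1 bond)
Conditions: 5,7-di-tert-butyl-3-phenylbenzoxazolium BF4 (1.2 equiv), pyridine, MTBE, rt, 15 min. Then [Ir(ppy)2(dtbbpy)]PF6 (1.5 mol %), Ni(TMHD)2 (10 mol %), quinuclidine, 18 (5 equiv, 1 M in THF), DMA/MTBE, 450 nm LEDs, rt.
Reagents that add atoms: vinyl bromide (18), C=CBr
Why: Proposed new method: the tertiary alcohol condenses with the benzoxazolium salt, excited Ir(III) oxidises the adduct, and deprotonation followed by β-scission releases the C15 tertiary radical, which is trapped by the vinyl–Ni(II) species formed from vinyl bromide; the small vinyl ligand and the open diketonate coordination sphere should favour C(sp3)–C(sp2) reductive elimination from Ni(III) over β-H elimination, giving the quaternary carbon without touching C14; the closest known reaction types are metallaphotoredox deoxygenative arylation of alcohols, Ni(TMHD)2 arylation of tertiary radicals, and decarboxylative vinylation of secondary/α-oxy radicals, whereas coupling of a tertiary radical with an unactivated vinyl halide has not been shown.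

**Step 15**
Reactants: 19
Product: 20, the C4 primary alcohol
Conditions: TBAF/AcOH (1:1), THF, 0 °C to rt
Reagents that add atoms: none
Why: Buffered fluoride desilylation leaves the ester, the acetonide and the alkenes intact.

**Step 16**
Reactants: 20
Product: 21, the C4 aldehyde
Conditions: Dess–Martin periodinane, NaHCO3, CH2Cl2, 0 °C
Reagents that add atoms: none
Why: Dess–Martin oxidation is neutral and does not epimerise the α-alkoxy aldehyde at C5.

**Step 17**
Reactants: 21; 22, (E)-but-2-enyltributylstannane
Product: 23, the (3S,4R)-homoallylic alcohol C5–CH(OH)–CH(Me)–CH=CH2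
Conditions: MgBr2·OEt2 (3 equiv), CH2Cl2, −25 °C; then 22
Reagents that add atoms: crotyltributylstannane (22), C/C=C/C[Sn](CCCC)(CCCC)CCCC
Why: In this Keck chelation-controlled crotylation Mg bridges the aldehyde O and the pyran O5, giving 4,5-syn attack, and the open SE2′ transition state gives 3,4-syn, so C5 sets C3 (S); C4 is only temporary.

**Step 18**
Reactants: 23
Product: 24, the 15-membered (E)-C1=C2 macrocycle with a 4R carbinol
Conditions: Grubbs II (10 mol %), CH2Cl2 (0.5 mM), reflux
Reagents that add atoms: none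
Why: Ring-closing metathesis joins the two terminal vinyl groups with loss of ethylene; the hindered, reversible closure next to C15 gives the E alkene, and the trisubstituted enoate does not react.

**Step 19**
Reactants: 24
Product: 25, the C4 ketone (spiro-acetonide retained)
Conditions: Dess–Martin periodinane, NaHCO3, CH2Cl2, 0 °C
Reagents that add atoms: none
Why: Buffered Dess–Martin oxidation of the only free OH avoids epimerisation at C3/C5 and avoids conjugation of the β,γ-enone.

**Step 20**
Reactants: 25
Product: 26, tonantzitlolone A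
Conditions: AcOH/THF/H2O (3:1:1), 40 °C
Reagents that add atoms: none
Why: Mild hydrolysis removes the labile anomeric acetonide, and the hemiketal settles as the thermodynamic anomer (axial OH, equatorial C10), which is C9 (R).

## Compound list

| No. | Name | SMILES | Role |
|---|---|---|---|
| 1 | (R)-TBDPS glycidyl ether | C1O[C@H]1CO[Si](c1ccccc1)(c1ccccc1)C(C)(C)C | starting material |
| 2 | ethyl propiolate | C#CC(=O)OCC | starting material |
| 3 | δ-hydroxy ynoate | CCOC(=O)C#CC[C@@H](O)CO[Si](c1ccccc1)(c1ccccc1)C(C)(C)C | intermediate |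
| 4 | unsaturated lactone | C1=C(C)C[C@H](CO[Si](c2ccccc2)(c2ccccc2)C(C)(C)C)OC1=O | intermediate |
| 5 | cis-4,6 lactone | C1[C@H](C)C[C@H](CO[Si](c2ccccc2)(c2ccccc2)C(C)(C)C)OC1=O | intermediate |
| 6 | 3,4-trans hydroxy lactone | O[C@H]1[C@H](C)C[C@H](CO[Si](c2ccccc2)(c2ccccc2)C(C)(C)C)OC1=O | intermediate |
| 7 | all-cis hydroxy lactone | O[C@@H]1[C@H](C)C[C@H](CO[Si](c2ccccc2)(c2ccccc2)C(C)(C)C)OC1=O | intermediate |
| 8 | ethyl (S)-5-oxotetrahydrofuran-2-carboxylate | O=C1CC[C@H](O1)C(=O)OCC | starting material |
| 9 | hydroxy lactone | O=C1CC[C@H](O1)C(C)(C)O | intermediate |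
| 10 | lactol | OC1CC[C@H](O1)C(C)(C)O | intermediate |
| 11 | alkyne diol | C#CCC[C@H](O)C(C)(C)O | intermediate |
| 12 | (E)-vinyl iodide diol | I/C=C(\C)CC[C@H](O)C(C)(C)O | intermediate |
| 13 | alkenyl hemiketal | O[C@@H]1[C@H](C)C[C@H](CO[Si](c2ccccc2)(c2ccccc2)C(C)(C)C)O[C@]1(O)/C=C(\C)CC[C@H](O)C(C)(C)O | intermediate |
| 14 | THF–pyran polyol | O[C@@H]1[C@H](C)C[C@H](CO[Si](c2ccccc2)(c2ccccc2)C(C)(C)C)O[C@]1(O)[C@@H](O)[C@@]1(C)CC[C@H](O1)C(C)(C)O | intermediate |
| 15 | spiro-acetonide | O[C@@H]1[C@H](C)C[C@H](CO[Si](c2ccccc2)(c2ccccc2)C(C)(C)C)O[C@]1(OC(C)(C)O2)[C@@H]2[C@@]1(C)CC[C@H](O1)C(C)(C)O | intermediate |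
| 16 | (E)-3-methylpent-2-enoic acid | CC/C(C)=C/C(=O)O | starting material |
| 17 | C8 ester | CC/C(C)=C/C(=O)O[C@@H]1[C@H](C)C[C@H](CO[Si](c2ccccc2)(c2ccccc2)C(C)(C)C)O[C@]1(OC(C)(C)O2)[C@@H]2[C@@]1(C)CC[C@H](O1)C(C)(C)O | intermediate |
| 18 | vinyl bromide | C=CBr | starting material |
| 19 | C15-vinyl compound | CC/C(C)=C/C(=O)O[C@@H]1[C@H](C)C[C@H](CO[Si](c2ccccc2)(c2ccccc2)C(C)(C)C)O[C@]1(OC(C)(C)O2)[C@@H]2[C@@]1(C)CC[C@H](O1)C(C)(C)C=C | intermediate |
| 20 | C4 alcohol | CC/C(C)=C/C(=O)O[C@@H]1[C@H](C)C[C@H](CO)O[C@]1(OC(C)(C)O2)[C@@H]2[C@@]1(C)CC[C@H](O1)C(C)(C)C=C | intermediate |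
| 21 | C4 aldehyde | CC/C(C)=C/C(=O)O[C@@H]1[C@H](C)C[C@H](C=O)O[C@]1(OC(C)(C)O2)[C@@H]2[C@@]1(C)CC[C@H](O1)C(C)(C)C=C | intermediate |
| 22 | (E)-crotyltributylstannane | C/C=C/C[Sn](CCCC)(CCCC)CCCC | starting material |
| 23 | RCM diene | CC/C(C)=C/C(=O)O[C@@H]1[C@H](C)C[C@H]([C@H](O)[C@@H](C)C=C)O[C@]1(OC(C)(C)O2)[C@@H]2[C@@]1(C)CC[C@H](O1)C(C)(C)C=C | intermediate |
| 24 | macrocyclic carbinol | CC/C(C)=C/C(=O)O[C@@H]1[C@H](C)C[C@H]2O[C@]1(OC(C)(C)O3)[C@@H]3[C@@]1(C)CC[C@H](O1)C(C)(C)/C=C/[C@H](C)[C@H]2O | intermediate |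
| 25 | macrocyclic ketone acetonide | CC/C(C)=C/C(=O)O[C@@H]1[C@H](C)C[C@H]2O[C@]1(OC(C)(C)O3)[C@@H]3[C@@]1(C)CC[C@H](O1)C(C)(C)/C=C/[C@H](C)C2=O | intermediate |
| 26 | tonantzitlolone A | CC/C(C)=C/C(=O)O[C@@H]1[C@H](C)C[C@H]2O[C@]1(O)[C@@H](O)[C@@]1(C)CC[C@H](O1)C(C)(C)/C=C/[C@H](C)C2=O | target |

## Summary
- Total steps: 20.
- Longest linear sequence: 16 steps (Steps 1–5, then 10–20).

**Steps most likely to fail**

1. **Step 14 (new tertiary-radical/vinyl–Ni coupling).** The risks are β-H elimination/isomerisation at Ni and simple radical reduction.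
   - Fallback, using known chemistry: convert 17 into its caesium oxalate with methyl chlorooxoacetate and then CsOH.
   - Run the established photoredox deoxygenative alkynylation with TIPS-ethynylbenziodoxolone or an ethynyl sulfone.
   - Treat with TBAF, which also removes the TBDPS group, and semi-hydrogenate over Lindlar catalyst to reach 20.

2. **Step 10 (polyanionic alkenyllithium plus α-alkoxide lactone).** The risks are poor solubility, enolisation and double addition.
   - Fallback: reduce 7 to the lactol with DIBAL-H.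
   - Couple it with unprotected 12 under Ni/Cr (Nozaki–Hiyama–Kishi) conditions.
   - Oxidise the allylic alcohol selectively with MnO2 to give 13.

3. **Step 5 (Mitsunobu inversion next to a β-branch).** The risk is elimination back to a butenolide-type lactone.
   - Fallback: omit Steps 3–5 and use unsaturated lactone 4 directly in Step 10.
   - After Steps 11–12 the only alkene left is C7=C8, inside a 2,3-unsaturated spiroketal.
   - Epoxidise it with mCPBA anti to the axial O9.
   - Open the epoxide reductively with Cp2TiCl and 1,4-cyclohexadiene. This gives the tertiary C7 radical, and H is delivered anti to the O–Ti group, producing the same axial C8-OH and equatorial C7-Me array.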